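## The problem

Compound 23 is a 2-hydroxychroman-4-one. A fully substituted ring A (5-OH, 6-OMe, 7-OH, 8-CH3) is fused through C4a and C8a to the six-membered lactol ring C, and C3 carries a hydroxy(4-hydroxyphenyl)methyl arm (C9). Ring A requires four oxygens on one benzene ring to be told apart: O6 is methylated, O5 and O7 end free, and O1, next to the C-methyl group, is part of ring C. There are three contiguous stereocentres. C2 is a hemiacetal and takes its thermodynamic configuration; C3 lies between the C4 ketone and the masked C2 aldehyde and can epimerise once the ketone exists; C9 is the only robust centre, so it should be set first and C3 then set by a reagent whose preference agrees with C9. The functions are fragile: the C9–C3–C4 β-hydroxy ketone can cleave by retro-aldol reaction or dehydrate, the 2-hydroxychromanone loses water to a chromone in acid, the p-hydroxybenzylic alcohol ionises easily, and the free phenolic ring is readily oxidised. The ketone should therefore appear late and the last steps must be near neutral. The enabling feature is that O1–C8a–C4a–C4 is the four-atom unit of an ortho-quinone methide of ring A, while C2–C3 is the carbonyl carbon and α-carbon of an aldehyde that carries C9. With C4 as a methylene, ring C is their formal [4+2] adduct, and C4, flanked by O1 and O5 (ortho) and O7 (para), is the benzylic position most easily oxidised afterwards.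

## Retrosynthesis

**Protecting groups (23 ⇒ 22 ⇒ 21).** No skeletal bond is cut. The three phenols are traced to benzyl ethers and the C2 and C9 hydroxyls to tert-butyldimethylsilyl ethers, leading through 22 to 21. Hydrogenolysis and buffered fluoride are near neutral. A C2 methyl acetal would instead need aqueous acid on a 2-alkoxychroman-4-one, the conditions under which such compounds lose water to chromones. One silyl group on both O2 and O9 lets one reagent free both. The forward steps must leave C3, now α to the ketone, untouched.

**C4 oxidation level (21 ⇒ 19).** The C4=O bond is removed, giving chroman 19 with a C4 methylene. Bringing C4 in as an acyl carbon would place C3 between two carbonyl-level carbons during the coupling; in 19 the C3–H is not acidic. The forward step is a benzylic oxidation that must select C4 (secondary, on the most electron-rich ring) over C9–H and the 8-methyl group.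

**Ring C (19 ⇒ 18 ⇒ 8 + 14).** After removal of the O2 silyl group, lactol 18 is cut at C3–C4 and O1–C2. This removes one ring, two skeletal bonds and two stereocentres at once and leaves two fragments of similar size, sulfone 8 and aldehyde 14, the latter with C9 as its only stereocentre. A C3–C9 aldol cut would demand a syn-selective aldol on a lactol-bearing chromanone; a C4–C4a acylation would demand acylation of a pentasubstituted arene by an α-branched, β-oxygenated acid. The forward reaction asks that 8 release quinone methide 15 under conditions that amine catalysis tolerates. Hence the sulfinate leaving group of 8 rather than the hydroxyl of 7, whose ionisation needs acid or heat. It also asks that the enamine of 14 add with control of the C3 face before it expels its β-silyloxy group.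

**Aldehyde (14 ⇒ 13 ⇒ 12 ⇒ 11 ⇒ 9 + 10).** 14 is traced to ester 13 and alcohol 12; the C9–H bond is cut to give β-keto ester 11, and the bond between the ester carbon (later C2) and C3 is cut to give ketone 9 and carbonate 10. A catalytic ketone reduction sets C9 more simply than an acetate aldol or an allylation–cleavage sequence, and aryl β-keto esters are reliable substrates. The forward steps ask for high enantioselectivity at C9 and a clean ester-to-aldehyde reduction.

**Quinone methide precursor (8 ⇒ 7 ⇒ 6).** The C–S bond is cut to give salicyl alcohol 7, which comes from salicylaldehyde 6. The formyl carbon of 6 is C4, so no separate carbon has to be introduced later. The substitution must proceed without self-condensation; ring A has no free position, which excludes self-arylation.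

**Ring A (6 ⇒ 5 ⇒ 4 ⇒ 3 ⇒ 1).** The C6–OMe bond is cut to bromide 5 and then to 4, the two benzyl C–O bonds to triol 3, and the aryl–CHO bond to 2,4,6-trihydroxytoluene 1. Formylating a preformed tetraoxygenated phenol would need a temporary group on O1 and about three more steps. Here the formyl group does three jobs: it chelates O1 (so O5 and O7 are benzylated and O1 stays free), it leaves a single ring position for C6 oxygenation para to O1, and it becomes C4. The forward steps ask for regioselective dibenzylation and for methoxylation of a hindered aryl bromide.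

## Roads not taken

**Alternative 1:** Ring A could be built instead of functionalised: the C4a–C8a bond is cut and the ring traced to cyclobutenone A2, assembled from squarate A3 by two organolithium additions and an O-methylation. Thermolysis would open A2 to a dienylketene whose 6π electrocyclisation and tautomerisation give phenol A1 with O1 as the only free hydroxyl. Its merit is that every substituent is placed by the order of additions, with no regiochemical ambiguity. In this respect it is better than the chosen plan, which relies on selectivity in steps 2 and 4. Its weak points are that it solves ring A only, so A1 still needs formylation, reduction and everything after. It also spends several cryogenic organometallic steps on a ring that 1 provides in five steps with C4 already attached. Finally, the isopropyl ethers of A1 come off only with strong Lewis acids, which the lactol and β-hydroxy ketone of 23 would not survive. The chosen plan sets against its certainty a shorter sequence, benzyl ethers removable by hydrogenolysis and two fallbacks for the selective steps.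

**Alternative 2:** C4–C4a and C8a–O1 are cut together. The aryne released from silyl triflate A6 by CsF would insert into the C–O bond of acid A5 to give ortho-hydroxyaryl ketone A4. Its merits are real: C4 arrives as the ketone, so no benzylic oxidation is needed, and A5 brings C3 and C9 already set. In oxidation-state economy this road is better than the chosen one. Its weak points are at the key step itself. The aryne is tetrasubstituted and flanked by a benzyloxy group on one side and a methyl group on the other, so the regiochemistry of carboxylate addition rests on a small difference. The acyl transfer to the aryl anion passes through a strained four-membered transition state and is hard for an α-branched acid. A4 is formed under basic fluoride with C3 already α to a ketone and β to a silyloxy group, which invites epimerisation and elimination. A6 also needs a long preparation. The chosen plan pays two extra steps (12 and 13) but keeps C3 non-acidic until the last protected intermediate.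

**Alternative 3:** The same two bonds (C3–C4 and O–C2) would be formed by a 1,3-dipolar cycloaddition of nitrile oxide A8 to (E)-enol ether A9, giving isoxazoline A7. N–O cleavage and hydrolysis would then unveil the C4 ketone and C2 aldehyde. Its merits are that C4 arrives at the ketone oxidation level, that no β-elimination-prone enamine is involved, that the doubly ortho-substituted A8 does not dimerise, and that the E geometry fixes the 4,5-trans relationship. It thus avoids both the sulfone and the DDQ step. Its weak points are that the C3 face is chosen by the allylic C9 centre alone, with no reagent to enforce it, and that a 1,2-disubstituted enol ether is a sluggish partner for a hindered nitrile oxide. A9 must be geometrically pure. O1 needs an acetal protecting group whose acidic removal, on a 2-alkoxychromanone, risks the chromone. The reductive N–O cleavage must also spare three benzyl ethers. The chosen plan sets against this catalyst control at C3 (matched with C9), fewer steps and an acid-free end-game.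

Key step: step 11

Assumption: C2 is a hemiacetal carbon that equilibrates through the open hydroxy aldehyde; the (2S) configuration of 23 (hydroxyl trans to the C3 side chain) is taken to be the thermodynamically preferred one, so no step is devoted to it.

## Route

Step 1
Reactants: 1 2,4,6-trihydroxytoluene
Product: 3 2,4,6-trihydroxy-3-methylbenzaldehyde, via iminium chloride 2 (not isolated)
Conditions: POCl3, DMF, EtOAc, 0 °C to rt; then H2O, 60 °C
Reagents that add atoms: N,N-dimethylformamide, CN(C)C=O; water, O
Why: Vilsmeier–Haack formylation; the two free ring positions of 1 are equivalent, so one aldehyde results, and precipitation of salt 2 prevents a second formylation before hydrolysis.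

Step 2
Reactants: 3 2,4,6-trihydroxy-3-methylbenzaldehyde
Product: 4 4,6-bis(benzyloxy)-2-hydroxy-3-methylbenzaldehyde
Conditions: BnBr (2.1 equiv), K2CO3, DMF, 0 °C to rt
Reagents that add atoms: benzyl bromide, BrCc1ccccc1
Why: Williamson etherification under chelation control: the hydroxyl para to the formyl group is the most acidic and reacts first, and of the two hydrogen-bonded ortho hydroxyls the one not flanked by the methyl group reacts next, leaving O1 free.

Step 3
Reactants: 4 4,6-bis(benzyloxy)-2-hydroxy-3-methylbenzaldehyde
Product: 5 2,4-bis(benzyloxy)-3-bromo-6-hydroxy-5-methylbenzaldehyde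
Conditions: NBS, MeCN, 0 °C
Reagents that add atoms: N-bromosuccinimide, O=C1CCC(=O)N1Br
Why: Electrophilic aromatic bromination; the only unsubstituted ring position is para to the free phenol and ortho to both benzyloxy groups, so the site is unambiguous.

Step 4
Reactants: 5 2,4-bis(benzyloxy)-3-bromo-6-hydroxy-5-methylbenzaldehyde
Product: 6 2,4-bis(benzyloxy)-6-hydroxy-3-methoxy-5-methylbenzaldehyde
Conditions: NaOMe, CuBr (cat.), MeOH–DMF, 110 °C (sealed)
Reagents that add atoms: sodium methoxide, [Na+].[O-]C
Why: Copper-catalysed Ullmann-type methoxylation of an aryl bromide, the reaction type that converts bromohydroxybenzaldehydes into their methyl ethers; the phenol and aldehyde are carried as the sodium phenoxide, and any hydrodebromination returns 4.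

Step 5
Reactants: 6 2,4-bis(benzyloxy)-6-hydroxy-3-methoxy-5-methylbenzaldehyde
Product: 7 3,5-bis(benzyloxy)-2-(hydroxymethyl)-4-methoxy-6-methylphenol
Conditions: NaBH4, THF–MeOH, 0 °C
Reagents that add atoms: none
Why: Hydride reduction of the aldehyde; at 0 °C the salicyl alcohol does not go on to the cresol, and it is used without exposure to acid.

Step 6
Reactants: 7 3,5-bis(benzyloxy)-2-(hydroxymethyl)-4-methoxy-6-methylphenol
Product: 8 3,5-bis(benzyloxy)-4-methoxy-2-methyl-6-{[(4-methylphenyl)sulfonyl]methyl}phenol
Conditions: 4-MeC6H4SO2Na, HCO2H–H2O, THF, rt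
Reagents that add atoms: sodium p-toluenesulfinate, Cc1ccc(cc1)S(=O)[O-].[Na+]
Why: SN1-type substitution: formic acid ionises the benzylic alcohol, which is stabilised by three oxygen donors, and sulfinate adds through sulfur to give the thermodynamically favoured sulfone. Ring A has no free position for self-arylation, and the sulfone is a leaving group that mild base can expel.

Step 7
Reactants: 9 4'-(benzyloxy)acetophenone; 10 diethyl carbonate
Product: 11 ethyl 3-[4-(benzyloxy)phenyl]-3-oxopropanoate
Conditions: NaH, THF, reflux; then aq. HCl
Reagents that add atoms: none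
Why: Crossed Claisen condensation of the ketone enolate with a non-enolisable carbonate, driven by deprotonation of the β-keto ester.

Step 8
Reactants: 11 ethyl 3-[4-(benzyloxy)phenyl]-3-oxopropanoate
Product: 12 ethyl (3S)-3-[4-(benzyloxy)phenyl]-3-hydroxypropanoate
Conditions: RuCl[(S,S)-TsDPEN](p-cymene) (1 mol %), HCO2H–Et3N (5:2), 40 °C
Reagents that add atoms: none
Why: Noyori–Ikariya asymmetric transfer hydrogenation; the (S,S) catalyst reduces aryl ketones to the (S)-carbinol (aryl ranked above the CH2 group), which sets C9. Formic acid makes the reduction irreversible and the benzyl ether is inert.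

Step 9
Reactants: 12 ethyl (3S)-3-[4-(benzyloxy)phenyl]-3-hydroxypropanoate
Product: 13 ethyl (3S)-3-[4-(benzyloxy)phenyl]-3-[(tert-butyldimethylsilyl)oxy]propanoate
Conditions: TBSCl, imidazole, DMF, rt
Reagents that add atoms: tert-butyldimethylsilyl chloride, CC(C)(C)[Si](C)(C)Cl
Why: Standard silylation of a secondary alcohol; the bulky silyloxide is a poor leaving group, which matters in step 11.

Step 10
Reactants: 13 ethyl (3S)-3-[4-(benzyloxy)phenyl]-3-[(tert-butyldimethylsilyl)oxy]propanoate
Product: 14 (3S)-3-[4-(benzyloxy)phenyl]-3-[(tert-butyldimethylsilyl)oxy]propanal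
Conditions: i-Bu2AlH (1.1 equiv), CH2Cl2, −78 °C; then aq. potassium sodium tartrate
Reagents that add atoms: none
Why: Partial reduction of an ester at low temperature; the aldehyde is released only on work-up, and C9 is not α to the carbonyl, so it cannot epimerise.

Step 11
Reactants: 8 3,5-bis(benzyloxy)-4-methoxy-2-methyl-6-{[(4-methylphenyl)sulfonyl]methyl}phenol; 14 (3S)-3-[4-(benzyloxy)phenyl]-3-[(tert-butyldimethylsilyl)oxy]propanal
Product: 18 (2S,3R)-5,7-bis(benzyloxy)-3-{(S)-[4-(benzyloxy)phenyl][(tert-butyldimethylsilyl)oxy]methyl}-6-methoxy-8-methylchroman-2-ol, via quinone methide 15 (not isolated), via enamine 16 (not isolated), via aminal 17 (not isolated)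
Conditions: (R)-2-[diphenyl(trimethylsilyloxy)methyl]pyrrolidine (20 mol %), Na2CO3, CH2Cl2, H2O (few equiv), 0 °C to rt
Reagents that add atoms: water, O (the lactol oxygen, delivered on hydrolysis of aminal 17)
Why: Secondary-amine-catalysed formal [4+2] annulation of an in situ ortho-quinone methide with an enolisable aldehyde, a known route to chroman-2-ols. Na2CO3 deprotonates the phenol of 8 and the phenoxide expels p-toluenesulfinate to give 15, while 14 and the catalyst form the (E)-enamine 16. The α-carbon of 16 (C3) adds to the exocyclic methylene of 15 (C4) in a Michael-type step driven by rearomatisation of ring A; the phenoxide O1 then closes on the iminium carbon C2 in a 6-exo-trig cyclisation to aminal 17, and water releases lactol 18 and the catalyst. C3 is set by the catalyst: the diphenyl(silyloxy)methyl group of the (R)-pyrrolidine covers one face of the s-trans enamine, and addition to the open face gives 3R. The C9 centre is matched with this: with its aryl group anti to the incoming electrophile and the siloxy group in the inside position, the same face is exposed. C2 is a hemiacetal and settles under thermodynamic control as the 2,3-trans (2S) lactol; C4 is a methylene, so no further centre arises. The step needs addition to be faster than loss of silanol from 16; fast release of 15 from the electron-rich sulfone, the poor leaving-group ability of the bulky silyloxide and the absence of acid secure this. Only O1 is free on ring A, so a single quinone methide and a single ring closure are possible.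

Step 12
Reactants: 18 (2S,3R)-5,7-bis(benzyloxy)-3-{(S)-[4-(benzyloxy)phenyl][(tert-butyldimethylsilyl)oxy]methyl}-6-methoxy-8-methylchroman-2-ol
Product: 19 (2R,3R)-5,7-bis(benzyloxy)-3-{(S)-[4-(benzyloxy)phenyl][(tert-butyldimethylsilyl)oxy]methyl}-2-[(tert-butyldimethylsilyl)oxy]-6-methoxy-8-methylchromane
Conditions: TBSCl, imidazole, DMF, rt
Reagents that add atoms: tert-butyldimethylsilyl chloride, CC(C)(C)[Si](C)(C)Cl
Why: Silylation of the lactol hydroxyl; it blocks ring opening to a free phenol that DDQ would oxidise and gives O2 the same group as O9. The anomer ratio does not matter because C2 is reset in step 14 (the descriptor changes to 2R only because silicon outranks carbon).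

Step 13
Reactants: 19 (2R,3R)-5,7-bis(benzyloxy)-3-{(S)-[4-(benzyloxy)phenyl][(tert-butyldimethylsilyl)oxy]methyl}-2-[(tert-butyldimethylsilyl)oxy]-6-methoxy-8-methylchromane
Product: 21 (2R,3R)-5,7-bis(benzyloxy)-3-{(S)-[4-(benzyloxy)phenyl][(tert-butyldimethylsilyl)oxy]methyl}-2-[(tert-butyldimethylsilyl)oxy]-6-methoxy-8-methylchroman-4-one, via benzylic alcohol 20 (not isolated)
Conditions: DDQ (2.5 equiv), CH2Cl2–pH 7 phosphate buffer (10:1), 0 °C to rt
Reagents that add atoms: water, O
Why: DDQ benzylic oxidation, known for 5,7-dialkoxychromans carrying benzyl ethers: hydride abstraction at C4 gives a cation stabilised by O1, O5 and O7, water adds to give 20, and a second equivalent oxidises this electron-rich benzylic alcohol to the aryl ketone. C4 is secondary and on the most electron-rich ring, so it should react before the primary 8-methyl group or C9–H.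

Step 14
Reactants: 21 (2R,3R)-5,7-bis(benzyloxy)-3-{(S)-[4-(benzyloxy)phenyl][(tert-butyldimethylsilyl)oxy]methyl}-2-[(tert-butyldimethylsilyl)oxy]-6-methoxy-8-methylchroman-4-one
Product: 22 (2S,3R)-5,7-bis(benzyloxy)-3-{(S)-[4-(benzyloxy)phenyl](hydroxy)methyl}-2-hydroxy-6-methoxy-8-methylchroman-4-one
Conditions: HF·pyridine, pyridine, THF, 0 °C to rt
Reagents that add atoms: none
Why: Fluoride cleavage of both silyl ethers under buffered, near-neutral conditions that spare the β-hydroxy ketone and the C3–H; the freed hemiacetal settles as the 2,3-trans (2S) lactol.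

Step 15
Reactants: 22 (2S,3R)-5,7-bis(benzyloxy)-3-{(S)-[4-(benzyloxy)phenyl](hydroxy)methyl}-2-hydroxy-6-methoxy-8-methylchroman-4-one
Product: 23 (2S,3R)-2,5,7-trihydroxy-3-[(S)-hydroxy(4-hydroxyphenyl)methyl]-6-methoxy-8-methylchroman-4-one
Conditions: H2 (1 atm), Pd/C, EtOAc, rt
Reagents that add atoms: none
Why: Hydrogenolysis of three aryl benzyl ethers in a neutral, aprotic medium; aryl benzyl ethers should cleave well before the benzylic C9–OH bond or the chelated aryl ketone reacts, and the product needs only filtration.

## Compound list

1 | 2,4,6-trihydroxytoluene | Cc1c(O)cc(O)cc1O | starting material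
2 | N-methyl-N-[(2,4,6-trihydroxy-3-methylphenyl)methylidene]methanaminium chloride | C[N+](C)=Cc1c(O)cc(O)c(C)c1O.[Cl-] | intermediate
3 | 2,4,6-trihydroxy-3-methylbenzaldehyde | Cc1c(O)cc(O)c(C=O)c1O | intermediate
4 | 4,6-bis(benzyloxy)-2-hydroxy-3-methylbenzaldehyde | Cc1c(O)c(C=O)c(OCc2ccccc2)cc1OCc1ccccc1 | intermediate
5 | 2,4-bis(benzyloxy)-3-bromo-6-hydroxy-5-methylbenzaldehyde | Cc1c(O)c(C=O)c(OCc2ccccc2)c(Br)c1OCc1ccccc1 | intermediate
6 | 2,4-bis(benzyloxy)-6-hydroxy-3-methoxy-5-methylbenzaldehyde | COc1c(OCc2ccccc2)c(C)c(O)c(C=O)c1OCc1ccccc1 | intermediate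
7 | 3,5-bis(benzyloxy)-2-(hydroxymethyl)-4-methoxy-6-methylphenol | COc1c(OCc2ccccc2)c(C)c(O)c(CO)c1OCc1ccccc1 | intermediate
8 | 3,5-bis(benzyloxy)-4-methoxy-2-methyl-6-{[(4-methylphenyl)sulfonyl]methyl}phenol | COc1c(OCc2ccccc2)c(C)c(O)c(CS(=O)(=O)c2ccc(C)cc2)c1OCc1ccccc1 | intermediate
9 | 4'-(benzyloxy)acetophenone | CC(=O)c1ccc(OCc2ccccc2)cc1 | starting material
10 | diethyl carbonate | CCOC(=O)OCC | starting material
11 | ethyl 3-[4-(benzyloxy)phenyl]-3-oxopropanoate | CCOC(=O)CC(=O)c1ccc(OCc2ccccc2)cc1 | intermediate
12 | ethyl (3S)-3-[4-(benzyloxy)phenyl]-3-hydroxypropanoate | CCOC(=O)C[C@H](O)c1ccc(OCc2ccccc2)cc1 | intermediate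
13 | ethyl (3S)-3-[4-(benzyloxy)phenyl]-3-[(tert-butyldimethylsilyl)oxy]propanoate | CCOC(=O)C[C@H](O[Si](C)(C)C(C)(C)C)c1ccc(OCc2ccccc2)cc1 | intermediate
14 | (3S)-3-[4-(benzyloxy)phenyl]-3-[(tert-butyldimethylsilyl)oxy]propanal | O=CC[C@H](O[Si](C)(C)C(C)(C)C)c1ccc(OCc2ccccc2)cc1 | intermediate
15 | 3,5-bis(benzyloxy)-4-methoxy-2-methyl-6-methylidenecyclohexa-2,4-dien-1-one | C=C1C(=O)C(C)=C(OCc2ccccc2)C(OC)=C1OCc1ccccc1 | intermediate
16 | (2R)-1-{(1E,3S)-3-[4-(benzyloxy)phenyl]-3-[(tert-butyldimethylsilyl)oxy]prop-1-en-1-yl}-2-{diphenyl[(trimethylsilyl)oxy]methyl}pyrrolidine | C[Si](C)(C)OC(c1ccccc1)(c1ccccc1)[C@H]1CCCN1/C=C/[C@H](O[Si](C)(C)C(C)(C)C)c1ccc(OCc2ccccc2)cc1 | intermediate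
17 | (3R)-5,7-bis(benzyloxy)-3-{(S)-[4-(benzyloxy)phenyl][(tert-butyldimethylsilyl)oxy]methyl}-2-[(2R)-2-{diphenyl[(trimethylsilyl)oxy]methyl}pyrrolidin-1-yl]-6-methoxy-8-methylchromane (C2 not defined) | COc1c(OCc2ccccc2)c(C)c2c(c1OCc1ccccc1)C[C@H]([C@H](O[Si](C)(C)C(C)(C)C)c1ccc(OCc3ccccc3)cc1)C(N1CCC[C@@H]1C(O[Si](C)(C)C)(c1ccccc1)c1ccccc1)O2 | intermediate
18 | (2S,3R)-5,7-bis(benzyloxy)-3-{(S)-[4-(benzyloxy)phenyl][(tert-butyldimethylsilyl)oxy]methyl}-6-methoxy-8-methylchroman-2-ol | COc1c(OCc2ccccc2)c(C)c2c(c1OCc1ccccc1)C[C@H]([C@H](O[Si](C)(C)C(C)(C)C)c1ccc(OCc3ccccc3)cc1)[C@@H](O)O2 | intermediate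
19 | (2R,3R)-5,7-bis(benzyloxy)-3-{(S)-[4-(benzyloxy)phenyl][(tert-butyldimethylsilyl)oxy]methyl}-2-[(tert-butyldimethylsilyl)oxy]-6-methoxy-8-methylchromane | COc1c(OCc2ccccc2)c(C)c2c(c1OCc1ccccc1)C[C@H]([C@H](O[Si](C)(C)C(C)(C)C)c1ccc(OCc3ccccc3)cc1)[C@@H](O[Si](C)(C)C(C)(C)C)O2 | intermediate
20 | (2R,3R)-5,7-bis(benzyloxy)-3-{(S)-[4-(benzyloxy)phenyl][(tert-butyldimethylsilyl)oxy]methyl}-2-[(tert-butyldimethylsilyl)oxy]-6-methoxy-8-methylchroman-4-ol (both C4 epimers) | COc1c(OCc2ccccc2)c(C)c2c(c1OCc1ccccc1)C(O)[C@H]([C@H](O[Si](C)(C)C(C)(C)C)c1ccc(OCc3ccccc3)cc1)[C@@H](O[Si](C)(C)C(C)(C)C)O2 | intermediate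
21 | (2R,3R)-5,7-bis(benzyloxy)-3-{(S)-[4-(benzyloxy)phenyl][(tert-butyldimethylsilyl)oxy]methyl}-2-[(tert-butyldimethylsilyl)oxy]-6-methoxy-8-methylchroman-4-one | COc1c(OCc2ccccc2)c(C)c2c(c1OCc1ccccc1)C(=O)[C@H]([C@H](O[Si](C)(C)C(C)(C)C)c1ccc(OCc3ccccc3)cc1)[C@@H](O[Si](C)(C)C(C)(C)C)O2 | intermediate
22 | (2S,3R)-5,7-bis(benzyloxy)-3-{(S)-[4-(benzyloxy)phenyl](hydroxy)methyl}-2-hydroxy-6-methoxy-8-methylchroman-4-one | COc1c(OCc2ccccc2)c(C)c2c(c1OCc1ccccc1)C(=O)[C@H]([C@H](O)c1ccc(OCc3ccccc3)cc1)[C@@H](O)O2 | intermediate
23 | (2S,3R)-2,5,7-trihydroxy-3-[(S)-hydroxy(4-hydroxyphenyl)methyl]-6-methoxy-8-methylchroman-4-one | COc1c(O)c(C)c2c(c1O)C(=O)[C@H]([C@H](O)c1ccc(O)cc1)[C@@H](O)O2 | target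

## Step count and least certain steps

Total step count: 15. Longest linear sequence: 11 steps (steps 1–6 and 11–15, from 1); the aldehyde branch (steps 7–10) joins at step 11.

**Step 11 (key step).** The most likely failure is loss of the β-silyloxy group from the enamine, giving the cinnamaldehyde-type iminium before the quinone methide is captured. Next are an eroded facial selectivity if the catalyst and C9 work against each other, and dimerisation of the quinone methide or N-alkylation of the catalyst. The fallback makes the C3–C4 bond by a Fráter–Seebach alkylation, in which the C9 alkoxide controls C3 and no enamine is involved. It sets out from 7 and 12 and returns at 19. Alcohol 7 would be silylated on both hydroxyls (TBSCl, imidazole) to bis-silyl ether F1, and Ph3PBr2 would convert the benzylic silyl ether selectively into benzylic bromide F2. Ester 12 would be deprotonated twice with LiN(i-Pr)2 (THF, −78 to −20 °C) and alkylated by F2 anti to the aryl group of the lithium chelate, giving anti hydroxy ester F3, which has the C3/C9 relationship of 23. Bu4NF would free the phenoxide, which lactonises onto the ethyl ester to give dihydrocoumarin F4. i-Bu2AlH at −78 °C would reduce the lactone to lactol diol F5, and TBSCl with imidazole would silylate both hydroxyls to give 19.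

**Step 2.** Regioselection between the two chelated hydroxyls may be incomplete, with some alkylation next to the methyl group and some over-benzylation, because the steric difference is modest. The fallback reaches the same compound by dealkylation instead of alkylation, from 3 back to 4. Exhaustive benzylation of 3 (BnBr, K2CO3, DMF, 60 °C) would give tribenzyl ether F6. MgBr2·OEt2 in toluene–Et2O would then remove one benzyl group ortho to the formyl group through the magnesium chelate. The ether between formyl and methyl is twisted out of the ring plane and is the more Lewis basic, so it is expected to be cleaved first.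

**Step 4.** Activation of a bromide flanked by two benzyloxy groups and para to a phenoxide may be slow, so hydrodebromination could dominate. The fallback introduces O6 by oxidation, from 4 to 6 without passing through 5. Elbs persulfate oxidation of 4 (K2S2O8, aq. NaOH–pyridine) would hydroxylate the position para to the phenol by way of aryl sulfate F7. Warm dilute HCl would hydrolyse F7 to hydroquinone F8. MeI (1 equiv) and K2CO3 in acetone would then methylate the new, non-chelated hydroxyl in preference to the chelated one and give 6.

**Step 13.** Site selectivity may be lost through hydride abstraction at C9–H or at the 8-methyl group once excess quinone is present, or the C4 cation may lose a proton to a chromene instead of capturing water. The fallback separates the two oxidations, from 19 to 21. One equivalent of DDQ at 0 °C in wet CH2Cl2 would be used and alcohol 20 isolated. Dess–Martin periodinane with NaHCO3, which cannot abstract benzylic hydride, would then oxidise 20 to 21. This detour makes no compound outside the list (entry F0).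

**Step 15.** Hydrogenolysis of the benzylic C9–O bond, which is activated by the para oxygen, or reduction of the ketone may compete with debenzylation. The fallback reverses the order of the last two steps, from 21 to 23. Hydrogenolysis of 21 (H2, Pd/C, EtOAc), with C9–O still shielded as its silyl ether, would give tris-phenol bis-silyl ether F9. HF·pyridine buffered with pyridine would then give 23.

## Further compounds

F1 | step 11 | {3,5-bis(benzyloxy)-2-{[(tert-butyldimethylsilyl)oxy]methyl}-4-methoxy-6-methylphenoxy}(tert-butyl)dimethylsilane | COc1c(OCc2ccccc2)c(C)c(O[Si](C)(C)C(C)(C)C)c(CO[Si](C)(C)C(C)(C)C)c1OCc1ccccc1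
F2 | step 11 | [3,5-bis(benzyloxy)-2-(bromomethyl)-4-methoxy-6-methylphenoxy](tert-butyl)dimethylsilane | COc1c(OCc2ccccc2)c(C)c(O[Si](C)(C)C(C)(C)C)c(CBr)c1OCc1ccccc1
F3 | step 11 | ethyl (2R,3S)-2-{2,4-bis(benzyloxy)-6-[(tert-butyldimethylsilyl)oxy]-3-methoxy-5-methylbenzyl}-3-[4-(benzyloxy)phenyl]-3-hydroxypropanoate | CCOC(=O)[C@H](Cc1c(O[Si](C)(C)C(C)(C)C)c(C)c(OCc2ccccc2)c(OC)c1OCc1ccccc1)[C@H](O)c1ccc(OCc2ccccc2)cc1
F4 | step 11 | (3R)-5,7-bis(benzyloxy)-3-{(S)-[4-(benzyloxy)phenyl](hydroxy)methyl}-6-methoxy-8-methylchroman-2-one | COc1c(OCc2ccccc2)c(C)c2c(c1OCc1ccccc1)C[C@H]([C@H](O)c1ccc(OCc3ccccc3)cc1)C(=O)O2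
F5 | step 11 | (2S,3R)-5,7-bis(benzyloxy)-3-{(S)-[4-(benzyloxy)phenyl](hydroxy)methyl}-6-methoxy-8-methylchroman-2-ol | COc1c(OCc2ccccc2)c(C)c2c(c1OCc1ccccc1)C[C@H]([C@H](O)c1ccc(OCc3ccccc3)cc1)[C@@H](O)O2
F6 | step 2 | 2,4,6-tris(benzyloxy)-3-methylbenzaldehyde | Cc1c(OCc2ccccc2)cc(OCc2ccccc2)c(C=O)c1OCc1ccccc1
F7 | step 4 | potassium 2,6-bis(benzyloxy)-3-formyl-4-hydroxy-5-methylphenyl sulfate | Cc1c(O)c(C=O)c(OCc2ccccc2)c(OS(=O)(=O)[O-])c1OCc1ccccc1.[K+]
F8 | step 4 | 2,4-bis(benzyloxy)-3,6-dihydroxy-5-methylbenzaldehyde | Cc1c(O)c(C=O)c(OCc2ccccc2)c(O)c1OCc1ccccc1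
F0 | step 13 | none | none
F9 | step 15 | (2R,3R)-2-[(tert-butyldimethylsilyl)oxy]-3-{(S)-[(tert-butyldimethylsilyl)oxy](4-hydroxyphenyl)methyl}-5,7-dihydroxy-6-methoxy-8-methylchroman-4-one | COc1c(O)c(C)c2c(c1O)C(=O)[C@H]([C@H](O[Si](C)(C)C(C)(C)C)c1ccc(O)cc1)[C@@H](O[Si](C)(C)C(C)(C)C)O2
A1 | alternative 1 | 3,5-diisopropoxy-4-methoxy-2-methylphenol | COc1c(OC(C)C)c(C)c(O)cc1OC(C)C
A2 | alternative 1 | 3-isopropoxy-4-(1-isopropoxyethenyl)-4-methoxy-2-methylcyclobut-2-en-1-one | CC1=C(OC(C)C)C(OC)(C(=C)OC(C)C)C1=O
A3 | alternative 1 | 3,4-diisopropoxycyclobut-3-ene-1,2-dione | CC(C)OC1=C(OC(C)C)C(=O)C1=O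
A4 | alternative 2 | (2R,3S)-1-[2,4-bis(benzyloxy)-6-hydroxy-3-methoxy-5-methylphenyl]-3-[4-(benzyloxy)phenyl]-2-(1,3-dioxolan-2-yl)-3-[(triisopropylsilyl)oxy]propan-1-one | COc1c(OCc2ccccc2)c(C)c(O)c(c1OCc1ccccc1)C(=O)[C@H]([C@H](O[Si](C(C)C)(C(C)C)C(C)C)c1ccc(OCc2ccccc2)cc1)C1OCCO1
A5 | alternative 2 | (2R,3S)-3-[4-(benzyloxy)phenyl]-2-(1,3-dioxolan-2-yl)-3-[(triisopropylsilyl)oxy]propanoic acid | OC(=O)[C@H]([C@H](O[Si](C(C)C)(C(C)C)C(C)C)c1ccc(OCc2ccccc2)cc1)C1OCCO1
A6 | alternative 2 | 3,5-bis(benzyloxy)-4-methoxy-2-methyl-6-(trimethylsilyl)phenyl trifluoromethanesulfonate | COc1c(OCc2ccccc2)c(C)c(OS(=O)(=O)C(F)(F)F)c([Si](C)(C)C)c1OCc1ccccc1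
A7 | alternative 3 | (4R,5S)-3-[2,4-bis(benzyloxy)-3-methoxy-6-(methoxymethoxy)-5-methylphenyl]-4-{(S)-[4-(benzyloxy)phenyl][(tert-butyldimethylsilyl)oxy]methyl}-5-methoxy-4,5-dihydroisoxazole | COc1c(OCc2ccccc2)c(C)c(OCOC)c(C2=NO[C@H](OC)[C@H]2[C@H](O[Si](C)(C)C(C)(C)C)c2ccc(OCc3ccccc3)cc2)c1OCc1ccccc1
A8 | alternative 3 | 2,4-bis(benzyloxy)-3-methoxy-6-(methoxymethoxy)-5-methylbenzonitrile oxide | COCOc1c(C)c(OCc2ccccc2)c(OC)c(OCc2ccccc2)c1C#[N+][O-]
A9 | alternative 3 | tert-butyl({(1S,2E)-1-[4-(benzyloxy)phenyl]-3-methoxyprop-2-en-1-yl}oxy)dimethylsilane | CO/C=C/[C@H](O[Si](C)(C)C(C)(C)C)c1ccc(OCc2ccccc2)cc1
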